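**Plan**

1. Numbering used throughout: C1 is the quaternary carbon with the angular methyl; the five-membered ring is C1–C2(OAc)–C3–C4(OH, i-Pr)–C5; the seven-membered ring is C5–C6(O-vanilloyl)–C7–C8(Me)–C9–C10–C1; β is the face of the C1 methyl.
2. Retrosynthesis: the epoxide and acetate come off, then C2–C3 is cut (Prins cyclisation) to a cycloheptene aldehyde; C5–C4, the C6–O bond (through a lactone to the C2 ester), C8=C9 (ring-closing metathesis), C6–C7, C1–C10 and C1–CH3 are cut back to methyl (R)-3-hydroxybutanoate, whose four carbons become C2, C1, C5 and C6.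
3. Forward order of rings: seven-membered ring first (metathesis), then a temporary C2-to-O6 lactone bridge that places O6 and steers the chemistry at C5, then the five-membered ring (key step), and the epoxide last.
4. The key event is possible because the C2 aldehyde sits on quaternary C1 (non-enolisable), the C3=C4 alkene is 1,1-disubstituted (tertiary cation at C4), and the C6 aroyloxy group lies 1,3 to C4 across C5, so its carbonyl oxygen can capture the C4 cation in a six-membered dioxanylium ring; the ring, the C4 carbinol and its configuration arise together.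
5. Stereochemistry: C1 from the chiral pool (relayed through the carbinol of 1); C6 from the lactone bridge; C5 from a stereospecific palladium formate hydrogenolysis; C4 from the ester tether in the key step; C2 from a C4–OH-directed reduction; C8/C9 from shielding of the β face by the C1 methyl.

Key step: step 11

Remark: methyl (R)-3-hydroxybutanoate, 2-bromo-3-methylbut-1-ene and 4-(benzyloxy)-3-methoxybenzoic acid are taken as commercial.

**Route**

Step 1
Reactants: 1 methyl (R)-3-hydroxybutanoate
Product: 2 methyl (2R,3R)-3-hydroxy-2-methylbutanoate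
Conditions: LDA (2.2 equiv), THF, −78 → −20 °C; MeI, −78 → 0 °C
Reagents that add atoms: iodomethane CI
Why: Frater–Seebach alkylation: the chelated alkoxide–enolate dianion should be methylated on the face away from the C3 methyl, giving the anti (2R,3R) ester.

Step 2
Reactants: 2 methyl (2R,3R)-3-hydroxy-2-methylbutanoate
Product: 3 methyl (2R)-2-[(1R)-1-hydroxyethyl]-2-methylpent-4-enoate
Conditions: LDA (2.5 equiv), THF, DMPU, −78 → −10 °C; allyl bromide, −78 → 0 °C
Reagents that add atoms: allyl bromide C=CCBr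
Why: A second Frater–Seebach alkylation on the same enolate face puts the allyl group where the methyl entered before, so the quaternary carbon (future C1) should form as a single (R) centre.

Step 3
Reactants: 3 methyl (2R)-2-[(1R)-1-hydroxyethyl]-2-methylpent-4-enoate
Product: 4 methyl (2R)-2-acetyl-2-methylpent-4-enoate
Conditions: Dess–Martin periodinane, CH2Cl2, rt
Reagents that add atoms: none
Why: Dess–Martin oxidation of the secondary alcohol to the ketone; the quaternary α-carbon cannot enolise, so its configuration is kept while the relay carbinol is removed.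

Step 4
Reactants: 4 methyl (2R)-2-acetyl-2-methylpent-4-enoate
Product: 5 methyl (2R)-2,6-dimethyl-3-oxo-2-(prop-2-en-1-yl)hept-6-enoate
Conditions: LDA (1.1 equiv), THF, −78 °C; 3-bromo-2-methylprop-1-ene, DMPU, −78 → −20 °C
Reagents that add atoms: 3-bromo-2-methylprop-1-ene C=C(C)CBr
Why: Enolate alkylation: the acetyl methyl is the only enolisable position, and its kinetic lithium enolate should be alkylated by the allylic bromide to form C6–C7.

Step 5
Reactants: 5 methyl (2R)-2,6-dimethyl-3-oxo-2-(prop-2-en-1-yl)hept-6-enoate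
Product: 6 methyl (1R)-1,5-dimethyl-2-oxocyclohept-5-ene-1-carboxylate
Conditions: second-generation Grubbs catalyst (5 mol %), CH2Cl2 (5 mM), 40 °C
Reagents that add atoms: none
Why: Ring-closing metathesis of the allyl group with the 1,1-disubstituted alkene should close the seven-membered ring and form the trisubstituted C8=C9 alkene with loss of ethylene.

Step 6
Reactants: 6 methyl (1R)-1,5-dimethyl-2-oxocyclohept-5-ene-1-carboxylate
Product: 8 (1R,6S)-1,4-dimethyl-7-oxabicyclo[4.2.1]non-3-ene-8,9-dione (C2 lactone carbonyl bridged to O6; C5 is the bridge ketone), via hydroxy ketone 7 (not isolated)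
Conditions: KN(SiMe3)2, THF, −78 °C; 2-(phenylsulfonyl)-3-phenyloxaziridine; AcOH quench; then camphorsulfonic acid (cat.), toluene, 4 Å MS, 80 °C
Reagents that add atoms: 2-(phenylsulfonyl)-3-phenyloxaziridine O=S(=O)(c1ccccc1)N1OC1c1ccccc1
Why: Enolate α-hydroxylation at C6 (the only enolisable carbon) followed by acid-catalysed equilibration of the ketol epimers and lactonisation; only the epimer with O6 cis to the C2 ester can close the five-membered lactone, which fixes C6.

Step 7
Reactants: 8 (1R,6S)-1,4-dimethyl-7-oxabicyclo[4.2.1]non-3-ene-8,9-dione; 9 2-bromo-3-methylbut-1-ene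
Product: 11 methyl (1R,6S)-1,4-dimethyl-9-(3-methylbut-1-en-2-yl)-8-oxo-7-oxabicyclo[4.2.1]non-3-en-9-yl carbonate (alkenyl group syn to the lactone bridge), via magnesium alkoxide 10 (not isolated)
Conditions: 9, Mg, THF (Grignard reagent); LaCl3·2LiCl (0.3 equiv), 8, THF, −40 °C; then ClCO2Me, −40 → 0 °C
Reagents that add atoms: 2-bromo-3-methylbut-1-ene (9) C=C(Br)C(C)C; methyl chloroformate COC(=O)Cl
Why: 1,2-Addition of an alkenyl Grignard reagent to the strained, non-enolisable C5 bridge ketone should occur from the face of the lactone bridge (no hydrogens there, and it can chelate the metal), placing the C5 oxygen over the four-carbon bridge; the alkoxide is trapped in situ as the carbonate before retro-aldol cleavage can occur.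

Step 8
Reactants: 11 methyl (1R,6S)-1,4-dimethyl-9-(3-methylbut-1-en-2-yl)-8-oxo-7-oxabicyclo[4.2.1]non-3-en-9-yl carbonate
Product: 12 (1R,6S)-1,4-dimethyl-9-(3-methylbut-1-en-2-yl)-7-oxabicyclo[4.2.1]non-3-en-8-one (H on C5 syn to the lactone bridge, alkenyl over the four-carbon bridge)
Conditions: Pd(OAc)2 (5 mol %), n-Bu3P (20 mol %), HCO2H, Et3N, THF, 60 °C
Reagents that add atoms: none
Why: Palladium-catalysed formate hydrogenolysis of an allylic carbonate: zerovalent palladium ionises C5–O anti to the carbonate and the formate hydride is passed from palladium to the more substituted terminus C5, so C5–H should form with inversion and the 1,1-disubstituted C3=C4 alkene is kept.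

Step 9
Reactants: 12 (1R,6S)-1,4-dimethyl-9-(3-methylbut-1-en-2-yl)-7-oxabicyclo[4.2.1]non-3-en-8-one; 13 4-(benzyloxy)-3-methoxybenzoic acid
Product: 15 6-[methoxy(methyl)carbamoyl]-3,6-dimethyl-7-(3-methylbut-1-en-2-yl)cyclohept-3-en-1-yl 4-(benzyloxy)-3-methoxybenzoate (ester oxygen cis to the amide, alkenyl trans to both), via hydroxy amide 14 (not isolated)
Conditions: MeNH(OMe)·HCl, i-PrMgCl, THF, −20 → 0 °C; aq. NH4Cl work-up; then 13, DCC, DMAP (cat.), CH2Cl2, 0 °C → rt
Reagents that add atoms: N,O-dimethylhydroxylamine hydrochloride CNOC.Cl; 4-(benzyloxy)-3-methoxybenzoic acid (13) COc1cc(C(=O)O)ccc1OCc1ccccc1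
Why: Weinreb aminolysis opens the temporary lactone at C2 and frees the C6 hydroxyl, which is acylated at once by Steglich esterification so that it cannot relactonise; no stereocentre is touched.

Step 10
Reactants: 15 6-[methoxy(methyl)carbamoyl]-3,6-dimethyl-7-(3-methylbut-1-en-2-yl)cyclohept-3-en-1-yl 4-(benzyloxy)-3-methoxybenzoate
Product: 16 6-formyl-3,6-dimethyl-7-(3-methylbut-1-en-2-yl)cyclohept-3-en-1-yl 4-(benzyloxy)-3-methoxybenzoate (ester oxygen cis to the formyl group, alkenyl trans to both)
Conditions: Cp2Zr(H)Cl (1.5 equiv), THF, rt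
Reagents that add atoms: none
Why: Reduction of a tertiary (Weinreb) amide to the aldehyde with Cp2Zr(H)Cl proceeds through a stable zirconated hemiaminal and should leave the aryl ester and the hindered alkenes untouched.

Step 11
Reactants: 16 6-formyl-3,6-dimethyl-7-(3-methylbut-1-en-2-yl)cyclohept-3-en-1-yl 4-(benzyloxy)-3-methoxybenzoate
Product: 19 6α-[4-(benzyloxy)-3-methoxybenzoyloxy]-5αH-dauc-8-ene-2β,4β-diol, via dioxanylium triflate 17 (not isolated), via silyl ether 18 (not isolated)
Conditions: Me3SiOTf (1.3 equiv), 2,6-di-tert-butyl-4-methylpyridine, CH2Cl2, −78 → −40 °C; sat. aq. NaHCO3, −40 → 0 °C; then 1 M HCl, THF, 0 °C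
Reagents that add atoms: water O
Why: Proposed new method: Me3SiOTf turns the non-enolisable C2 aldehyde into a silyloxocarbenium ion, the 1,1-disubstituted C3=C4 alkene attacks it through C3 (Prins cyclisation), and the tertiary C4 cation is captured by the carbonyl oxygen of the C6 aroyloxy group, 1,3 to C4 across C5, to give the 2-aryl-1,3-dioxan-2-ylium ion 17, which water opens to the C4 alcohol and the C6 ester (the acid treatment also removes the silyl group and lets any C4 ester migrate to the less hindered O6). The closest known reactions are Lewis-acid Prins cyclisations of 4-methylenealkanals to cyclopentanols and the capture of carbocations by neighbouring acyloxy groups, which have not been combined in this way. The cyclopentane closes 5-endo-trig at the alkene (exo at the C=O+ bond), and the temporary dioxanylium ring closes by six-membered combination of the ester oxygen with the C4 cation. C4 is controlled by C5 and C6, because the tether reaches only the β face of the cyclopentyl cation and gives the cis-fused dioxanylium, hence 4β-O with the isopropyl group α; C2 is expected to form with the silyloxy group pseudo-equatorial (2β, cis to the C1 methyl), is not relied upon and is inverted in steps 12 and 13. The step needs chemoselectivity for C3=C4 over the C8=C9 ring alkene (which could reach C2 only through a four-membered ring or a secondary cation, while the hindered pyridine keeps the medium free of protons) and capture of the C4 cation faster than proton loss or hydride shift, which the 1,3-placement of the ester carbonyl secures.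

Step 12
Reactants: 19 6α-[4-(benzyloxy)-3-methoxybenzoyloxy]-5αH-dauc-8-ene-2β,4β-diol
Product: 20 6α-[4-(benzyloxy)-3-methoxybenzoyloxy]-4β-hydroxy-5αH-dauc-8-en-2-one
Conditions: Dess–Martin periodinane, pyridine, CH2Cl2, 0 °C → rt
Reagents that add atoms: none
Why: Dess–Martin oxidation converts the secondary C2 carbinol (either epimer) into the ketone; the tertiary C4 hydroxyl is inert and the base-free medium avoids retro-aldol cleavage of the β-hydroxy ketone.

Step 13
Reactants: 20 6α-[4-(benzyloxy)-3-methoxybenzoyloxy]-4β-hydroxy-5αH-dauc-8-en-2-one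
Product: 21 6α-[4-(benzyloxy)-3-methoxybenzoyloxy]-5αH-dauc-8-ene-2α,4β-diol
Conditions: Me4NBH(OAc)3, MeCN/AcOH, −30 → −20 °C
Reagents that add atoms: none
Why: Hydroxyl-directed (Evans–Saksena) reduction: the C4 alkoxy-borohydride should deliver hydride intramolecularly to the β face of the C2 ketone, giving the anti 1,3-diol with 2α-OH.

Step 14
Reactants: 21 6α-[4-(benzyloxy)-3-methoxybenzoyloxy]-5αH-dauc-8-ene-2α,4β-diol
Product: 22 2α-acetoxy-6α-[4-(benzyloxy)-3-methoxybenzoyloxy]-5αH-dauc-8-en-4β-ol
Conditions: Ac2O, DMAP, pyridine, CH2Cl2, 0 °C → rt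
Reagents that add atoms: acetic anhydride CC(=O)OC(C)=O
Why: DMAP-catalysed acetylation should acylate the secondary C2 hydroxyl and leave the tertiary C4 hydroxyl free.

Step 15
Reactants: 22 2α-acetoxy-6α-[4-(benzyloxy)-3-methoxybenzoyloxy]-5αH-dauc-8-en-4β-ol
Product: 23 2α-acetoxy-6α-[4-(benzyloxy)-3-methoxybenzoyloxy]-8α,9α-epoxy-5αH-daucan-4β-ol
Conditions: mCPBA, CH2Cl2, 0 °C
Reagents that add atoms: mCPBA OOC(=O)c1cccc(Cl)c1
Why: Prilezhaev epoxidation of the only remaining alkene should occur on the α face, away from the axial C1 methyl that shields the β face, giving the 8α,9α-epoxide.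

Step 16
Reactants: 23 2α-acetoxy-6α-[4-(benzyloxy)-3-methoxybenzoyloxy]-8α,9α-epoxy-5αH-daucan-4β-ol
Product: 24 2α-acetoxy-8α,9α-epoxy-6α-(4-hydroxy-3-methoxybenzoyloxy)-5αH-daucan-4β-ol (target)
Conditions: H2 (1 atm), Pd/C, EtOAc, rt
Reagents that add atoms: none
Why: Hydrogenolysis of the benzyl ether frees the phenol; the trisubstituted epoxide, the two esters and the tertiary alcohol should be stable under these neutral conditions.

**Compound list**

1 | methyl (R)-3-hydroxybutanoate | C[C@@H](O)CC(=O)OC | starting material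
2 | methyl (2R,3R)-3-hydroxy-2-methylbutanoate | C[C@@H](O)[C@@H](C)C(=O)OC | intermediate
3 | methyl (2R)-2-[(1R)-1-hydroxyethyl]-2-methylpent-4-enoate | C[C@@H](O)[C@@](C)(CC=C)C(=O)OC | intermediate
4 | methyl (2R)-2-acetyl-2-methylpent-4-enoate | CC(=O)[C@@](C)(CC=C)C(=O)OC | intermediate
5 | methyl (2R)-2,6-dimethyl-3-oxo-2-(prop-2-en-1-yl)hept-6-enoate | C=C(C)CCC(=O)[C@@](C)(CC=C)C(=O)OC | intermediate
6 | methyl (1R)-1,5-dimethyl-2-oxocyclohept-5-ene-1-carboxylate | COC(=O)[C@]1(C)CC=C(C)CCC1=O | intermediate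
7 | methyl (1R)-3-hydroxy-1,5-dimethyl-2-oxocyclohept-5-ene-1-carboxylate (both C3 epimers) | COC(=O)[C@]1(C)CC=C(C)CC(O)C1=O | intermediate
8 | (1R,6S)-1,4-dimethyl-7-oxabicyclo[4.2.1]non-3-ene-8,9-dione | O=C1O[C@H]2CC(C)=CC[C@]1(C)C2=O | intermediate
9 | 2-bromo-3-methylbut-1-ene | C=C(Br)C(C)C | starting material
10 | bromomagnesium (1R,6S)-1,4-dimethyl-9-(3-methylbut-1-en-2-yl)-8-oxo-7-oxabicyclo[4.2.1]non-3-en-9-olate (alkenyl syn to the lactone bridge) | O=C1O[C@H]2CC(C)=CC[C@]1(C)[C@@]2(O[Mg]Br)C(=C)C(C)C | intermediate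
11 | methyl (1R,6S)-1,4-dimethyl-9-(3-methylbut-1-en-2-yl)-8-oxo-7-oxabicyclo[4.2.1]non-3-en-9-yl carbonate (alkenyl syn to the lactone bridge) | O=C1O[C@H]2CC(C)=CC[C@]1(C)[C@@]2(OC(=O)OC)C(=C)C(C)C | intermediate
12 | (1R,6S)-1,4-dimethyl-9-(3-methylbut-1-en-2-yl)-7-oxabicyclo[4.2.1]non-3-en-8-one (H-9 syn to the lactone bridge) | O=C1O[C@H]2CC(C)=CC[C@]1(C)[C@@H]2C(=C)C(C)C | intermediate
13 | 4-(benzyloxy)-3-methoxybenzoic acid | COc1cc(C(=O)O)ccc1OCc1ccccc1 | starting material
14 | 3-hydroxy-N-methoxy-N,1,5-trimethyl-2-(3-methylbut-1-en-2-yl)cyclohept-5-ene-1-carboxamide (3-OH cis to the amide, 2-alkenyl trans to both) | O[C@H]1CC(C)=CC[C@@](C)(C(=O)N(C)OC)[C@@H]1C(=C)C(C)C | intermediate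
15 | 6-[methoxy(methyl)carbamoyl]-3,6-dimethyl-7-(3-methylbut-1-en-2-yl)cyclohept-3-en-1-yl 4-(benzyloxy)-3-methoxybenzoate (ester oxygen cis to the amide, alkenyl trans to both) | COc1cc(C(=O)O[C@H]2CC(C)=CC[C@@](C)(C(=O)N(C)OC)[C@@H]2C(=C)C(C)C)ccc1OCc1ccccc1 | intermediate
16 | 6-formyl-3,6-dimethyl-7-(3-methylbut-1-en-2-yl)cyclohept-3-en-1-yl 4-(benzyloxy)-3-methoxybenzoate (ester oxygen cis to the formyl group, alkenyl trans to both) | COc1cc(C(=O)O[C@H]2CC(C)=CC[C@@](C)(C=O)[C@@H]2C(=C)C(C)C)ccc1OCc1ccccc1 | intermediate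
17 | 2-aryl-1,3-dioxan-2-ylium triflate bridging O4 and O6 of the 2β-(trimethylsilyloxy)dauc-8-ene | COc1cc(C2=[O+][C@H]3CC(C)=CC[C@@]4(C)[C@H](O[Si](C)(C)C)C[C@@](O2)(C(C)C)[C@H]34)ccc1OCc1ccccc1.[O-]S(=O)(=O)C(F)(F)F | intermediate
18 | 6α-[4-(benzyloxy)-3-methoxybenzoyloxy]-2β-(trimethylsilyloxy)-5αH-dauc-8-en-4β-ol | COc1cc(C(=O)O[C@H]2CC(C)=CC[C@@]3(C)[C@H](O[Si](C)(C)C)C[C@@](O)(C(C)C)[C@H]23)ccc1OCc1ccccc1 | intermediate
19 | 6α-[4-(benzyloxy)-3-methoxybenzoyloxy]-5αH-dauc-8-ene-2β,4β-diol | COc1cc(C(=O)O[C@H]2CC(C)=CC[C@@]3(C)[C@H](O)C[C@@](O)(C(C)C)[C@H]23)ccc1OCc1ccccc1 | intermediate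
20 | 6α-[4-(benzyloxy)-3-methoxybenzoyloxy]-4β-hydroxy-5αH-dauc-8-en-2-one | COc1cc(C(=O)O[C@H]2CC(C)=CC[C@@]3(C)C(=O)C[C@@](O)(C(C)C)[C@H]23)ccc1OCc1ccccc1 | intermediate
21 | 6α-[4-(benzyloxy)-3-methoxybenzoyloxy]-5αH-dauc-8-ene-2α,4β-diol | COc1cc(C(=O)O[C@H]2CC(C)=CC[C@@]3(C)[C@@H](O)C[C@@](O)(C(C)C)[C@H]23)ccc1OCc1ccccc1 | intermediate
22 | 2α-acetoxy-6α-[4-(benzyloxy)-3-methoxybenzoyloxy]-5αH-dauc-8-en-4β-ol | COc1cc(C(=O)O[C@H]2CC(C)=CC[C@@]3(C)[C@@H](OC(C)=O)C[C@@](O)(C(C)C)[C@H]23)ccc1OCc1ccccc1 | intermediate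
23 | 2α-acetoxy-6α-[4-(benzyloxy)-3-methoxybenzoyloxy]-8α,9α-epoxy-5αH-daucan-4β-ol | COc1cc(C(=O)O[C@H]2C[C@@]3(C)O[C@H]3C[C@@]3(C)[C@@H](OC(C)=O)C[C@@](O)(C(C)C)[C@H]23)ccc1OCc1ccccc1 | intermediate
24 | 2α-acetoxy-8α,9α-epoxy-6α-(4-hydroxy-3-methoxybenzoyloxy)-5αH-daucan-4β-ol | COc1cc(C(=O)O[C@H]2C[C@@]3(C)O[C@H]3C[C@@]3(C)[C@@H](OC(C)=O)C[C@@](O)(C(C)C)[C@H]23)ccc1O | target

**Step count and risks**

Total step count: 16. Longest linear sequence: 16 steps (from 1).

Steps most likely to fail:

Step 11 (Proposed new method). The C4 cation may be lost by proton elimination or by hydride shift from the isopropyl methine before the C6 ester carbonyl captures it, or the hydrolysis of the dioxanylium ion may leave the acyl group on the tertiary oxygen. The fallback uses known chemistry, sets out from 16 and comes back at 19. A SnCl4-mediated chloro-Prins cyclisation of 16 (CH2Cl2, −78 °C) should give the 4-chloro-2β-hydroxy tertiary chloride F1. Silver-assisted solvolysis (AgOTf, 2,6-lutidine, wet acetone) then ionises C4–Cl with 1,3-participation of the C6 ester, and water returns 19.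

Step 7. The β-alkoxy lactone 10 may fragment by retro-aldol cleavage of C1–C5, or the Grignard reagent may add from the face of the four-carbon bridge. The fallback sets out from 8 and comes back at 12; it replaces the alkenyl addition by a one-carbon homologation and also makes step 8 unnecessary. Wittig methylenation of 8 (Ph3P=CH2) gives the exocyclic alkene F2. 9-BBN then NaBO3 should hydroborate only this 1,1-disubstituted alkene, from the lactone face, to give the primary alcohol F3 with the C5 hydrogen already in place. Dess–Martin oxidation gives the aldehyde F4, i-PrMgCl at −78 °C gives the secondary carbinol F5, a second Dess–Martin oxidation gives the isopropyl ketone F6, and Zn/CH2Br2/TiCl4 methylenation returns 12.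

Step 15. The epoxidation may show poor facial selectivity (attack on the β face), which cannot be corrected later. The fallback sets out from 22 and comes back at 23. NBS in aqueous THF forms the bromonium ion on the more exposed face and water opens it at the tertiary C8, giving the bromohydrin F7. Ag2O then closes the epoxide with inversion at C9, which puts the oxygen on the face opposite to the one the peracid reaches.

Further compounds
F1 | step 11 | 6α-[4-(benzyloxy)-3-methoxybenzoyloxy]-4-chloro-5αH-dauc-8-en-2β-ol (C4 epimers) | COc1cc(C(=O)O[C@H]2CC(C)=CC[C@@]3(C)[C@H](O)CC(Cl)(C(C)C)[C@H]23)ccc1OCc1ccccc1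
F2 | step 7 | (1R,6S)-1,4-dimethyl-9-methylidene-7-oxabicyclo[4.2.1]non-3-en-8-one | O=C1O[C@H]2CC(C)=CC[C@]1(C)C2=C
F3 | step 7 | (1R,6S)-9-(hydroxymethyl)-1,4-dimethyl-7-oxabicyclo[4.2.1]non-3-en-8-one (H-9 syn to the lactone bridge) | O=C1O[C@H]2CC(C)=CC[C@]1(C)[C@@H]2CO
F4 | step 7 | (1R,6S)-1,4-dimethyl-8-oxo-7-oxabicyclo[4.2.1]non-3-ene-9-carbaldehyde (H-9 syn to the lactone bridge) | O=C1O[C@H]2CC(C)=CC[C@]1(C)[C@@H]2C=O
F5 | step 7 | (1R,6S)-9-(1-hydroxy-2-methylpropyl)-1,4-dimethyl-7-oxabicyclo[4.2.1]non-3-en-8-one (carbinol epimers) | O=C1O[C@H]2CC(C)=CC[C@]1(C)[C@@H]2C(O)C(C)C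
F6 | step 7 | (1R,6S)-1,4-dimethyl-9-(2-methylpropanoyl)-7-oxabicyclo[4.2.1]non-3-en-8-one (H-9 syn to the lactone bridge) | O=C1O[C@H]2CC(C)=CC[C@]1(C)[C@@H]2C(=O)C(C)C
F7 | step 15 | 2α-acetoxy-6α-[4-(benzyloxy)-3-methoxybenzoyloxy]-9β-bromo-5αH-daucane-4β,8α-diol | COc1cc(C(=O)O[C@H]2C[C@@](C)(O)[C@H](Br)C[C@@]3(C)[C@@H](OC(C)=O)C[C@@](O)(C(C)C)[C@H]23)ccc1OCc1ccccc1
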